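**Plan**

1. Atom labels: C1 ester carbon, C2, ring O1–O2–C3–C4–C5–C6 (1,2-dioxane), side chain C7=C8–C9–C10. The retrosynthesis first cuts C8–ethyl, then C8–C9 together with C10–ethyl, which leaves a ring-bound C7 dibromoalkene, 1-hexene and Et3Al.
2. Enabling feature: C8 of the exocyclic E-trisubstituted C7=C8 alkene on the quaternary ring carbon C6 bears two different alkyl groups. The one trans to the ring (C9–C10) is a 2-ethylhexyl unit, that is 1-hexene plus ethyl, so a C7=CBr2 group can be alkylated twice, trans position first.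
3. The dibromoalkene is traced to the C7 aldehyde (glycol cleavage of a C7–C8 diol). The ring is cut at C3–O2 (peroxide conjugate addition to a C2=C3 enoate) and at C6–O1 (perhydrolysis of a C6–C7 epoxide).
4. The open chain is cut at C2=C3 (Wittig), C4–C5 (auxiliary-controlled alkylation with an E-allylic bromide) and C6=C7 (Wittig).
5. Forward order: chain C3–C8, enoate, epoxide, hydroperoxide, closure of the only ring (the 1,2-dioxane), C7 aldehyde, dibromoalkene, then the side chain in two couplings.
6. Stereochemistry: C4 from the oxazolidinone; C6 from Sharpless epoxidation followed by inversion on perhydrolysis; C3 from the chair-like ring closure; C10 from the zirconium catalyst; the C7=C8 geometry from the order in which the two bromides are replaced.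

Key step: step 14

Remark (assumption): the (+)-enantiomer of bis(1-neomenthylindenyl)zirconium dichloride, (NMI)2ZrCl2, is assumed to deliver the S-configured 2-ethylhexyl group, by analogy with the sense of induction of the (−)-enantiomer in methylalumination of 1-alkenes; oxidation of an aliquot of the alane to 2-ethylhexan-1-ol would show the sense, and the other catalyst enantiomer would be used if it is reversed.

**Route**

Step 1
Reactants: 1 2-[(tert-butyldimethylsilyl)oxy]acetaldehyde; 2 ethyl 2-(triphenylphosphoranylidene)butanoate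
Product: 3 ethyl (2E)-4-[(tert-butyldimethylsilyl)oxy]-2-ethylbut-2-enoate
Conditions: CH2Cl2, 0 → 23 °C
Reagents that add atoms: none
Why: Wittig olefination with the α-ethyl stabilised ylide should be E-selective, which places the silyloxymethyl carbon (C8) cis to the ethyl group and trans to the ester carbon that becomes C5.

Step 2
Reactants: 3 ethyl (2E)-4-[(tert-butyldimethylsilyl)oxy]-2-ethylbut-2-enoate
Product: 4 (2E)-4-[(tert-butyldimethylsilyl)oxy]-2-ethylbut-2-en-1-ol
Conditions: i-Bu2AlH (2.2 equiv), CH2Cl2, −78 °C; aqueous sodium potassium tartrate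
Reagents that add atoms: none
Why: 1,2-Reduction of the conjugated ester with i-Bu2AlH should give the allylic alcohol without touching the silyl ether or the alkene geometry.

Step 3
Reactants: 4 (2E)-4-[(tert-butyldimethylsilyl)oxy]-2-ethylbut-2-en-1-ol
Product: 5 {[(2E)-4-bromo-3-ethylbut-2-en-1-yl]oxy}(tert-butyl)dimethylsilane
Conditions: CBr4, PPh3, CH2Cl2, 0 °C
Reagents that add atoms: carbon tetrabromide, BrC(Br)(Br)Br
Why: The Appel reaction converts the primary allylic alcohol into the bromide under neutral conditions, so the silyl ether and the E geometry should survive.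

Step 4
Reactants: 6 (4S)-4-benzyl-1,3-oxazolidin-2-one; 7 butanoyl chloride
Product: 9 (4S)-4-benzyl-3-butanoyl-1,3-oxazolidin-2-one, via N-lithio oxazolidinone 8 (not isolated)
Conditions: n-BuLi, THF, −78 °C; then 7, −78 → 0 °C
Reagents that add atoms: none
Why: N-Acylation of the lithiated oxazolidinone with the acid chloride is the standard entry to the Evans imide.

Step 5
Reactants: 9 (4S)-4-benzyl-3-butanoyl-1,3-oxazolidin-2-one; 5 {[(2E)-4-bromo-3-ethylbut-2-en-1-yl]oxy}(tert-butyl)dimethylsilane
Product: 11 (4S)-4-benzyl-3-[(2R,4E)-6-[(tert-butyldimethylsilyl)oxy]-2,4-diethylhex-4-enoyl]-1,3-oxazolidin-2-one, via sodium Z-enolate 10 (not isolated)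
Conditions: NaN(SiMe3)2, THF, −78 °C; then 5, −78 → −40 °C
Reagents that add atoms: none
Why: In the Evans asymmetric alkylation the chelated sodium Z-enolate is attacked by the reactive allylic bromide on the face opposite the benzyl group, which forms C4–C5 and sets C4 as R.

Step 6
Reactants: 11 (4S)-4-benzyl-3-[(2R,4E)-6-[(tert-butyldimethylsilyl)oxy]-2,4-diethylhex-4-enoyl]-1,3-oxazolidin-2-one
Product: 12 (2R,4E)-6-[(tert-butyldimethylsilyl)oxy]-2,4-diethylhex-4-en-1-ol
Conditions: LiBH4, H2O (1 equiv), Et2O, 0 °C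
Reagents that add atoms: none
Why: Reductive removal of the auxiliary with LiBH4 should free the primary alcohol at C3 and return the oxazolidinone without epimerising C4.

Step 7
Reactants: 12 (2R,4E)-6-[(tert-butyldimethylsilyl)oxy]-2,4-diethylhex-4-en-1-ol; 13 methyl (triphenylphosphoranylidene)acetate
Product: 15 methyl (2E,4R,6E)-8-[(tert-butyldimethylsilyl)oxy]-4,6-diethylocta-2,6-dienoate, via aldehyde 14 (not isolated)
Conditions: Dess–Martin periodinane, CH2Cl2, 0 → 23 °C; then 13 (3 equiv), 23 °C
Reagents that add atoms: none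
Why: Dess–Martin oxidation followed in the same flask by Wittig olefination with the stabilised ylide should give the E-enoate while the epimerisable α-branched aldehyde is never stored.

Step 8
Reactants: 15 methyl (2E,4R,6E)-8-[(tert-butyldimethylsilyl)oxy]-4,6-diethylocta-2,6-dienoate
Product: 16 methyl (2E,4R,6E)-4,6-diethyl-8-hydroxyocta-2,6-dienoate
Conditions: HF·pyridine, pyridine, THF, 0 → 23 °C
Reagents that add atoms: none
Why: Fluoride-mediated desilylation under mildly acidic conditions frees the allylic alcohol and avoids conjugate addition to the enoate or deprotonation at C4.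

Step 9
Reactants: 16 methyl (2E,4R,6E)-4,6-diethyl-8-hydroxyocta-2,6-dienoate
Product: 17 methyl (2E,4R)-4-ethyl-5-[(2R,3R)-2-ethyl-3-(hydroxymethyl)oxiran-2-yl]pent-2-enoate
Conditions: Ti(OiPr)4 (10 mol %), D-(−)-diisopropyl tartrate (12 mol %), t-BuOOH, 4 Å molecular sieves, CH2Cl2, −20 °C
Reagents that add atoms: tert-butyl hydroperoxide, CC(C)(C)OO
Why: In the Sharpless asymmetric epoxidation the titanium–tartrate complex delivers oxygen to one face of the allylic alcohol alkene only, so D-(−)-tartrate should set C6 and C7 as R,R under reagent control while the electron-poor enoate stays untouched.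

Step 10
Reactants: 17 methyl (2E,4R)-4-ethyl-5-[(2R,3R)-2-ethyl-3-(hydroxymethyl)oxiran-2-yl]pent-2-enoate
Product: 18 methyl (2E,4R,6S,7R)-4,6-diethyl-6-hydroperoxy-7,8-dihydroxyoct-2-enoate
Conditions: H2O2 (anhydrous, Et2O solution, excess), H3PMo12O40 (3 mol %), Et2O, 23 °C
Reagents that add atoms: hydrogen peroxide, OO
Why: In this acid-catalysed epoxide perhydrolysis H2O2 should open the activated oxirane at the tertiary carbon C6 in a borderline SN2 process with inversion, which gives the 6S tertiary hydroperoxide and leaves the C7–C8 diol.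

Step 11
Reactants: 18 methyl (2E,4R,6S,7R)-4,6-diethyl-6-hydroperoxy-7,8-dihydroxyoct-2-enoate
Product: 19 methyl 2-[(3S,4R,6S)-6-[(1R)-1,2-dihydroxyethyl]-4,6-diethyl-1,2-dioxan-3-yl]acetate
Conditions: Et2NH (0.2 equiv), CF3CH2OH, 23 °C
Reagents that add atoms: none
Why: In this intramolecular oxa-Michael (peroxy-Michael) addition the hydroperoxide, more acidic and more nucleophilic than the alcohols, should close the 1,2-dioxane in a 6-exo-trig mode through a chair with both ethyl groups and the acceptor equatorial, which sets C3 as S (3,4-trans).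

Step 12
Reactants: 19 methyl 2-[(3S,4R,6S)-6-[(1R)-1,2-dihydroxyethyl]-4,6-diethyl-1,2-dioxan-3-yl]acetate
Product: 20 methyl 2-[(3S,4R,6S)-4,6-diethyl-6-formyl-1,2-dioxan-3-yl]acetate
Conditions: NaIO4, THF–H2O, 0 → 23 °C
Reagents that add atoms: none
Why: Malaprade glycol cleavage removes C8 as formaldehyde and leaves the non-enolisable aldehyde at C7, the dialkyl peroxide being inert to periodate.

Step 13
Reactants: 20 methyl 2-[(3S,4R,6S)-4,6-diethyl-6-formyl-1,2-dioxan-3-yl]acetate
Product: 21 methyl 2-[(3S,4R,6S)-6-(2,2-dibromoethenyl)-4,6-diethyl-1,2-dioxan-3-yl]acetate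
Conditions: CBr4 (2.2 equiv), PPh3 (4.0 equiv), CH2Cl2, 0 °C, premixed; then 20, 0 °C
Reagents that add atoms: carbon tetrabromide, BrC(Br)(Br)Br
Why: The Ramirez dibromo-olefination with the preformed ylide (no free phosphine left to reduce the O–O bond) should convert the hindered aldehyde into the 1,1-dibromoalkene under non-basic conditions that spare the ester.

Step 14
Reactants: 21 methyl 2-[(3S,4R,6S)-6-(2,2-dibromoethenyl)-4,6-diethyl-1,2-dioxan-3-yl]acetate; 22 hex-1-ene; 23 triethylaluminium
Product: 26 methyl 2-[(3S,4R,6S)-6-[(1Z,4S)-2-bromo-4-ethyloct-1-en-1-yl]-4,6-diethyl-1,2-dioxan-3-yl]acetate, via alane 24 (not isolated), via alkylzinc triflate 25 (not isolated)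
Conditions: 22 (2 equiv), 23 (2 equiv), (+)-(NMI)2ZrCl2 (5 mol %), CH2Cl2, 0 → 23 °C; evaporation (60 °C, 0.1 mmHg); Zn(OTf)2 (2 equiv), DMF, 70 °C; then 21 (1 equiv), Pd(DPEphos)Cl2 (5 mol %), THF–DMF, 0 → 23 °C
Reagents that add atoms: none
Why: Zirconium-catalysed asymmetric carboalumination inserts 22 into the Zr–ethyl bond of the chiral zirconocene (C10–ethyl bond) and alkyl exchange with 23 releases alane 24, which Zn(OTf)2 in DMF converts into alkylzinc 25; zerovalent palladium formed from Pd(DPEphos)Cl2 then inserts into one C–Br bond of 21, and transmetalation and reductive elimination form C8–C9 (Negishi coupling). The closest known reaction types are the one-pot carboalumination–zinc transmetalation–palladium coupling with alkenyl bromides and the trans-selective monoalkylation of 1,1-dibromoalkenes by alkylzinc reagents. No ring is closed in this step. The new stereocentre C10 is set by the catalyst alone (facial selection of the alkene by the neomenthylindenyl ligands), the (+)-enantiomer being chosen for the S configuration. The step needs site selectivity between the two bromides, and the substrate secures it because the bromide cis to the fully substituted C6 is shielded, so that oxidative addition should occur at the trans C–Br bond and the reaction should stop at the Z-monobromide. It also needs the 2-ethylhexyl group to be transferred in preference to ethyl, which is why 23 is stripped exhaustively (mixed alanes exchange alkyl groups, so stripping should also lower the ethyl content) before zinc is added.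

Step 15
Reactants: 26 methyl 2-[(3S,4R,6S)-6-[(1Z,4S)-2-bromo-4-ethyloct-1-en-1-yl]-4,6-diethyl-1,2-dioxan-3-yl]acetate
Product: 27 methyl 2-[(3S,4R,6S)-6-[(1E,4S)-2,4-diethyloct-1-en-1-yl]-4,6-diethyl-1,2-dioxan-3-yl]acetate
Conditions: EtZnCl (3 equiv, from Et2Zn and ZnCl2), Pd(tBu3P)2 (3 mol %), THF, 23 °C
Reagents that add atoms: ethylzinc chloride, CC[Zn]Cl (generated from diethylzinc, CC[Zn]CC)
Why: In this Negishi coupling zerovalent palladium bearing tBu3P inserts into the remaining C8–Br bond, and ethyl transfer from zinc followed by fast reductive elimination should replace bromine with retention of the alkene geometry.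

**Compound list**

1 | 2-[(tert-butyldimethylsilyl)oxy]acetaldehyde | O=CCO[Si](C)(C)C(C)(C)C | starting material
2 | ethyl 2-(triphenylphosphoranylidene)butanoate | CCOC(=O)C(CC)=P(c1ccccc1)(c1ccccc1)c1ccccc1 | starting material
3 | ethyl (2E)-4-[(tert-butyldimethylsilyl)oxy]-2-ethylbut-2-enoate | CCOC(=O)/C(CC)=C/CO[Si](C)(C)C(C)(C)C | intermediate
4 | (2E)-4-[(tert-butyldimethylsilyl)oxy]-2-ethylbut-2-en-1-ol | OC/C(CC)=C/CO[Si](C)(C)C(C)(C)C | intermediate
5 | {[(2E)-4-bromo-3-ethylbut-2-en-1-yl]oxy}(tert-butyl)dimethylsilane | BrC/C(CC)=C/CO[Si](C)(C)C(C)(C)C | intermediate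
6 | (4S)-4-benzyl-1,3-oxazolidin-2-one | O=C1OC[C@H](Cc2ccccc2)N1 | starting material
7 | butanoyl chloride | CCCC(=O)Cl | starting material
8 | lithium salt of 6 (N-lithio oxazolidinone) | [Li]N1C(=O)OC[C@@H]1Cc1ccccc1 | intermediate
9 | (4S)-4-benzyl-3-butanoyl-1,3-oxazolidin-2-one | CCCC(=O)N1C(=O)OC[C@@H]1Cc1ccccc1 | intermediate
10 | sodium (Z)-enolate of 9 | CC/C=C(\O[Na])N1C(=O)OC[C@@H]1Cc1ccccc1 | intermediate
11 | (4S)-4-benzyl-3-[(2R,4E)-6-[(tert-butyldimethylsilyl)oxy]-2,4-diethylhex-4-enoyl]-1,3-oxazolidin-2-one | O=C(N1C(=O)OC[C@@H]1Cc1ccccc1)[C@H](CC)C/C(CC)=C/CO[Si](C)(C)C(C)(C)C | intermediate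
12 | (2R,4E)-6-[(tert-butyldimethylsilyl)oxy]-2,4-diethylhex-4-en-1-ol | OC[C@H](CC)C/C(CC)=C/CO[Si](C)(C)C(C)(C)C | intermediate
13 | methyl (triphenylphosphoranylidene)acetate | COC(=O)C=P(c1ccccc1)(c1ccccc1)c1ccccc1 | starting material
14 | (2R,4E)-6-[(tert-butyldimethylsilyl)oxy]-2,4-diethylhex-4-enal | O=C[C@H](CC)C/C(CC)=C/CO[Si](C)(C)C(C)(C)C | intermediate
15 | methyl (2E,4R,6E)-8-[(tert-butyldimethylsilyl)oxy]-4,6-diethylocta-2,6-dienoate | COC(=O)/C=C/[C@H](CC)C/C(CC)=C/CO[Si](C)(C)C(C)(C)C | intermediate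
16 | methyl (2E,4R,6E)-4,6-diethyl-8-hydroxyocta-2,6-dienoate | COC(=O)/C=C/[C@H](CC)C/C(CC)=C/CO | intermediate
17 | methyl (2E,4R)-4-ethyl-5-[(2R,3R)-2-ethyl-3-(hydroxymethyl)oxiran-2-yl]pent-2-enoate | COC(=O)/C=C/[C@H](CC)C[C@@]1(CC)O[C@@H]1CO | intermediate
18 | methyl (2E,4R,6S,7R)-4,6-diethyl-6-hydroperoxy-7,8-dihydroxyoct-2-enoate | COC(=O)/C=C/[C@H](CC)C[C@](CC)(OO)[C@H](O)CO | intermediate
19 | methyl 2-[(3S,4R,6S)-6-[(1R)-1,2-dihydroxyethyl]-4,6-diethyl-1,2-dioxan-3-yl]acetate | OC[C@@H](O)[C@]1(CC)C[C@@H](CC)[C@H](CC(=O)OC)OO1 | intermediate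
20 | methyl 2-[(3S,4R,6S)-4,6-diethyl-6-formyl-1,2-dioxan-3-yl]acetate | O=C[C@]1(CC)C[C@@H](CC)[C@H](CC(=O)OC)OO1 | intermediate
21 | methyl 2-[(3S,4R,6S)-6-(2,2-dibromoethenyl)-4,6-diethyl-1,2-dioxan-3-yl]acetate | BrC(Br)=C[C@]1(CC)C[C@@H](CC)[C@H](CC(=O)OC)OO1 | intermediate
22 | hex-1-ene | C=CCCCC | starting material
23 | triethylaluminium | CC[Al](CC)CC | starting material
24 | diethyl[(2S)-2-ethylhexyl]alane | CCCC[C@H](CC)C[Al](CC)CC | intermediate
25 | [(2S)-2-ethylhexyl]zinc trifluoromethanesulfonate | CCCC[C@H](CC)C[Zn]OS(=O)(=O)C(F)(F)F | intermediate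
26 | methyl 2-[(3S,4R,6S)-6-[(1Z,4S)-2-bromo-4-ethyloct-1-en-1-yl]-4,6-diethyl-1,2-dioxan-3-yl]acetate | CCCC[C@H](CC)C/C(=C/[C@]1(CC)C[C@@H](CC)[C@H](CC(=O)OC)OO1)Br | intermediate
27 | methyl 2-[(3S,4R,6S)-6-[(1E,4S)-2,4-diethyloct-1-en-1-yl]-4,6-diethyl-1,2-dioxan-3-yl]acetate | CCCC[C@H](CC)C/C(=C/[C@]1(CC)C[C@@H](CC)[C@H](CC(=O)OC)OO1)CC | target

**Totals**

Total step count: 15.
Longest linear sequence: 14 steps (from 1 through steps 1–3 and 5–15 to 27).

**Steps most likely to fail**

Step 14. Ethyl groups that remain on aluminium and zinc may be transferred to palladium in competition with the β-branched 2-ethylhexyl group, and aluminium Lewis acids or low-valent metal species may cleave the O–O bond. The fallback sets out from 22 and 23 and comes back at 26. The carboalumination is run on its own and alane 24 is quenched with iodine (THF, 0 → 23 °C) to give (3S)-3-(iodomethyl)heptane F1, which is purified. Zinc insertion (Zn dust, LiCl, THF, 40 °C) then gives [(2S)-2-ethylhexyl]zinc iodide F2, which carries no ethyl groups and no aluminium salts. F2 is coupled with 21 under Pd(DPEphos)Cl2 in THF to give 26.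

Step 11. The ring closure may show low facial selectivity at C3 (the acceptor taking the axial position in the chair), or the conjugate addition may reverse during isolation. The fallback sets out from 12 and comes back at 19. Alcohol 12 is oxidised to aldehyde 14 as before, and a Still–Gennari olefination (methyl bis(2,2,2-trifluoroethyl)phosphonoacetate, KN(SiMe3)2, 18-crown-6, THF, −78 °C) gives methyl (2Z,4R,6E)-8-[(tert-butyldimethylsilyl)oxy]-4,6-diethylocta-2,6-dienoate F3. Desilylation with HF·pyridine gives methyl (2Z,4R,6E)-4,6-diethyl-8-hydroxyocta-2,6-dienoate F4. Sharpless epoxidation with D-(−)-diisopropyl tartrate gives methyl (2Z,4R)-4-ethyl-5-[(2R,3R)-2-ethyl-3-(hydroxymethyl)oxiran-2-yl]pent-2-enoate F5. Perhydrolysis as in step 10 gives methyl (2Z,4R,6S,7R)-4,6-diethyl-6-hydroperoxy-7,8-dihydroxyoct-2-enoate F6. In the Z-enoate, allylic 1,3-strain holds H-4 in the alkene plane, so the tethered peroxide should reach only the face that leads to the 3,4-trans ring, and treatment with Et2NH in CF3CH2OH should give 19.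

Step 15. Oxidative addition at the bromide cis to the quaternary C6 may be slow, and the ethylpalladium intermediate may undergo β-hydride elimination (net reduction of the C–Br bond) or the alkene may isomerise. The fallback sets out from 26 and comes back at 27. Stille coupling with tributyl(vinyl)stannane (Pd(tBu3P)2, toluene, 50 °C) transfers a group that cannot undergo β-hydride elimination and gives methyl 2-[(3S,4R,6S)-6-[(1Z,4S)-2-ethenyl-4-ethyloct-1-en-1-yl]-4,6-diethyl-1,2-dioxan-3-yl]acetate F7. Diimide (from KO2CN=NCO2K and acetic acid, MeOH, 0 °C) should then reduce the monosubstituted vinyl group much faster than the trisubstituted alkene and leave the O–O bond intact, giving 27.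

**Further compounds**

F1 | step 14 | (3S)-3-(iodomethyl)heptane | CCCC[C@H](CC)CI
F2 | step 14 | [(2S)-2-ethylhexyl]zinc iodide | CCCC[C@H](CC)C[Zn]I
F3 | step 11 | methyl (2Z,4R,6E)-8-[(tert-butyldimethylsilyl)oxy]-4,6-diethylocta-2,6-dienoate | COC(=O)/C=C\[C@H](CC)C/C(CC)=C/CO[Si](C)(C)C(C)(C)C
F4 | step 11 | methyl (2Z,4R,6E)-4,6-diethyl-8-hydroxyocta-2,6-dienoate | COC(=O)/C=C\[C@H](CC)C/C(CC)=C/CO
F5 | step 11 | methyl (2Z,4R)-4-ethyl-5-[(2R,3R)-2-ethyl-3-(hydroxymethyl)oxiran-2-yl]pent-2-enoate | COC(=O)/C=C\[C@H](CC)C[C@@]1(CC)O[C@@H]1CO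
F6 | step 11 | methyl (2Z,4R,6S,7R)-4,6-diethyl-6-hydroperoxy-7,8-dihydroxyoct-2-enoate | COC(=O)/C=C\[C@H](CC)C[C@](CC)(OO)[C@H](O)CO
F7 | step 15 | methyl 2-[(3S,4R,6S)-6-[(1Z,4S)-2-ethenyl-4-ethyloct-1-en-1-yl]-4,6-diethyl-1,2-dioxan-3-yl]acetate | CCCC[C@H](CC)C/C(=C/[C@]1(CC)C[C@@H](CC)[C@H](CC(=O)OC)OO1)C=C
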